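The route hinges on disconnecting the carbocycle between C6 and C7 (isochromene numbering). The ester-bearing C7 flanks the C8 carbonyl and its neighbour C6 carries the free hydroxyl, the pattern of an aldol adduct; while C7 is still a CH it can be acyloxylated by carboxylate alkylation. A single catalytic, stereoconvergent 6-(enolendo)-exo-trig aldol of a racemic open-chain 6-aroyloxy-5-oxoheptanal then forms the cyclohexanone and fixes quaternary C7 and carbinol C6 together. The pyran ring follows: enone formation, conjugate alkynylation at C4a, hydroxymethylation at C8a, re-oxidation and 6-endo-dig closure of the C1 hydroxyl onto C3.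

Key step: step 8

Remark: ArCO2 denotes the 2-methoxy-6-methyl-4-(triisopropylsilyloxy)benzoate residue (the phenol carries the triisopropylsilyl group so that it survives carboxylate, base and silyl triflate steps); locants C1 to C8a in the Why lines are those of the isochromene skeleton of the target.
Assumption: the sense of induction of the guanidine in step 8 cannot be read from precedent; the catalyst enantiomer used is the one that favours the (1R,2R) aldol.

Step 1
Reactants: 1 2,4-dihydroxy-6-methylbenzaldehyde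
Product: 2 2-hydroxy-6-methyl-4-(triisopropylsilyloxy)benzaldehyde
Conditions: TIPSCl (1.05 equiv), imidazole, DMF, 0 °C → rt
Reagents that add atoms: chlorotri(propan-2-yl)silane, CC(C)[Si](Cl)(C(C)C)C(C)C
Why: The 2-hydroxyl is tied up in a hydrogen bond to the formyl oxygen and is hindered, so silyl ether formation should occur only at the free 4-hydroxyl (chemoselective silylation).

Step 2
Reactants: 2 2-hydroxy-6-methyl-4-(triisopropylsilyloxy)benzaldehyde
Product: 3 2-methoxy-6-methyl-4-(triisopropylsilyloxy)benzaldehyde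
Conditions: MeI, K2CO3, acetone, 50 °C
Reagents that add atoms: iodomethane, CI
Why: Williamson ether synthesis on the chelated phenol; the bulky aryl triisopropylsilyl ether tolerates anhydrous carbonate.

Step 3
Reactants: 3 2-methoxy-6-methyl-4-(triisopropylsilyloxy)benzaldehyde
Product: 4 2-methoxy-6-methyl-4-(triisopropylsilyloxy)benzoic acid (ArCO2H)
Conditions: NaClO2, NaH2PO4, 2-methylbut-2-ene, t-BuOH/H2O, rt
Reagents that add atoms: sodium chlorite, [Na+].[O-]Cl=O
Why: Pinnick oxidation converts the hindered, electron-rich aldehyde to the acid at weakly acidic pH that leaves the aryl silyl ether intact, the alkene scavenging hypochlorous acid.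

Step 4
Reactants: 5 2-bromopropanoyl chloride (racemic)
Product: 6 2-bromo-N-methoxy-N-methylpropanamide (racemic)
Conditions: MeNHOMe·HCl, pyridine, CH2Cl2, 0 °C
Reagents that add atoms: N,O-dimethylhydroxylamine hydrochloride, CNOC.Cl
Why: N-acylation by the acid chloride (Weinreb amide formation) is much faster than displacement of the secondary bromide.

Step 5
Reactants: 6 2-bromo-N-methoxy-N-methylpropanamide; 7 5-bromopent-1-ene
Product: 10 2-bromooct-7-en-3-one (racemic), via pent-4-enylmagnesium bromide 8 (not isolated), via bromomagnesium hemiaminal chelate 9 (not isolated)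
Conditions: 7, Mg, THF, rt; then 6, THF, −78 → 0 °C; aq NH4Cl
Reagents that add atoms: none
Why: Weinreb ketone synthesis, in which the Grignard reagent adds once to give a magnesium chelate that collapses to the ketone only on work-up, acyl addition at low temperature outrunning attack at the secondary bromide.

Step 6
Reactants: 10 2-bromooct-7-en-3-one; 4 2-methoxy-6-methyl-4-(triisopropylsilyloxy)benzoic acid
Product: 11 3-oxooct-7-en-2-yl ArCO2 (racemic)
Conditions: Cs2CO3 (0.55 equiv), DMF, rt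
Reagents that add atoms: none
Why: SN2 displacement of the activated alpha-bromo ketone by the caesium carboxylate, an O-alkylation that is insensitive to the two ortho substituents which would block an acyl-transfer esterification.

Step 7
Reactants: 11 3-oxooct-7-en-2-yl ArCO2
Product: 13 3,7-dioxoheptan-2-yl ArCO2 (racemic; the 6-aroyloxy-5-oxoheptanal), via secondary ozonide 12 (not isolated)
Conditions: O3, CH2Cl2, −78 °C; then Me2S, −78 °C → rt
Reagents that add atoms: ozone, [O-][O+]=O
Why: Ozonolysis with reductive work-up cleaves the terminal alkene, which is far more reactive towards ozone than the ester-deactivated arene, to the aldehyde.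

Step 8
Reactants: 13 3,7-dioxoheptan-2-yl ArCO2 (racemic)
Product: 14 (1R,2R)-2-hydroxy-1-methyl-6-oxocyclohexyl ArCO2, the (2R,3R)-2-aroyloxy-3-hydroxy-2-methylcyclohexanone
Conditions: trans-2,6-di-tert-butyl-2,3,5,6-tetrahydro-1H-imidazo[1,2-a]imidazole (10 mol %) in the antipode that leads to (1R,2R)-14, toluene (0.02 M), −20 °C
Reagents that add atoms: none
Why: Proposed new method: the chiral bicyclic guanidine, a base of amidine strength, removes the C7–H flanked by the ketone and the aroyloxy group, which erases the only stereocentre of either enantiomer of 13 and gives one guanidinium enolate ion pair; the enolate adds to the tethered aldehyde and proton return frees 14 and the base, so the whole racemate can converge on one product. The closest known reactions are guanidine- and amine–thiourea-catalysed direct aldol and nitroaldol additions, direct aldol additions of alpha-oxygenated ketones under dinuclear zinc catalysis and amidine-mediated aldol cyclisations of 1,5-keto aldehydes; new is the dynamic use of a racemic alpha-acyloxy ketone to create a quaternary carbinol ester. The carbocycle closes in the 6-(enolendo)-exo-trig mode, the enolate C=C lying inside the new ring. C7 is set by the catalyst, whose tert-butyl groups shield one face of the planar enolate, and C6 is set relative to it by a closed chair in which the two guanidinium N–H bonds bridge enolate oxygen and aldehyde oxygen: the aroyloxy group sits syn to the enolate oxygen and pseudo-equatorial, the aldehyde oxygen pseudo-axial, so the hydroxyl should emerge cis to the ester as (6R,7R). The step needs enolisation at C7 only and no intermolecular aldol: enolates at the other ketone alpha-carbon or at the aldehyde alpha-carbon can close only four-membered rings and revert, the 2,6-disubstituted aroyl group resists migration and cleavage, the quaternary aldol cannot dehydrate, and high dilution disfavours dimerisation.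

Step 9
Reactants: 14 (1R,2R)-2-hydroxy-1-methyl-6-oxocyclohexyl ArCO2
Product: 15 (1R,6R)-1-methyl-2,6-bis(triethylsilyloxy)cyclohex-2-en-1-yl ArCO2
Conditions: TESOTf (2.5 equiv), Et3N, CH2Cl2, −78 → 0 °C
Reagents that add atoms: triethylsilyl trifluoromethanesulfonate, CC[Si](CC)(CC)OS(=O)(=O)C(F)(F)F
Why: Silyl triflate and amine silylate the alcohol and soft-enolise the ketone, which can enolise only towards C8a because C7 is quaternary, so one silyl enol ether forms and the aldol is protected against retro-aldol cleavage.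

Step 10
Reactants: 15 (1R,6R)-1-methyl-2,6-bis(triethylsilyloxy)cyclohex-2-en-1-yl ArCO2
Product: 16 (1R,6R)-1-methyl-2-oxo-6-(triethylsilyloxy)cyclohex-3-en-1-yl ArCO2
Conditions: Pd(OAc)2 (1.1 equiv), MeCN, rt
Reagents that add atoms: none
Why: Saegusa–Ito oxidation, in which the palladium enolate from the silyl enol ether undergoes beta-hydride elimination to the C8a=C4a enone without touching C6 or C7.

Step 11
Reactants: 17 (E)-but-2-enal
Product: 18 (3E)-1,1-dibromopenta-1,3-diene
Conditions: CBr4, PPh3, CH2Cl2, 0 °C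
Reagents that add atoms: tetrabromomethane, BrC(Br)(Br)Br
Why: Corey–Fuchs dibromo-olefination of the aldehyde by the dibromomethylene ylide, with the E alkene retained.

Step 12
Reactants: 16 (1R,6R)-1-methyl-2-oxo-6-(triethylsilyloxy)cyclohex-3-en-1-yl ArCO2; 18 (3E)-1,1-dibromopenta-1,3-diene
Product: 21 (1R,6R)-2-(tert-butyldimethylsilyloxy)-1-methyl-4-[(3E)-pent-3-en-1-yn-1-yl]-6-(triethylsilyloxy)cyclohex-2-en-1-yl ArCO2 (C4 epimers), via lithium pentenynide 19 (not isolated), via alkynylzinc bromide 20 (not isolated)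
Conditions: 18, n-BuLi (2 equiv), Et2O, −78 → 0 °C; ZnBr2, 0 °C; then 16, TBSOTf, −40 °C
Reagents that add atoms: tert-butyldimethylsilyl trifluoromethanesulfonate, CC(C)(C)[Si](C)(C)OS(=O)(=O)C(F)(F)F
Why: Butyllithium converts the dibromoalkene into the lithium acetylide (bromine–lithium exchange, Fritsch–Buttenberg–Wiechell rearrangement, deprotonation), and after transmetalation the alkynylzinc bromide undergoes silyl triflate-promoted conjugate addition at C4a, a known reaction of cyclohexenones that gives the regiodefined silyl enol ether; the new C4a centre is erased later.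

Step 13
Reactants: 21 (1R,6R)-2-(tert-butyldimethylsilyloxy)-1-methyl-4-[(3E)-pent-3-en-1-yn-1-yl]-6-(triethylsilyloxy)cyclohex-2-en-1-yl ArCO2
Product: 22 (1R,6R)-3-(hydroxymethyl)-1-methyl-2-oxo-4-[(3E)-pent-3-en-1-yn-1-yl]-6-(triethylsilyloxy)cyclohexyl ArCO2 (C3 and C4 not defined)
Conditions: 37 % aq HCHO, Sc(OTf)3 (10 mol %), THF, 0 °C → rt
Reagents that add atoms: formaldehyde, C=O
Why: Mukaiyama aldol reaction of the silyl enol ether with aqueous formaldehyde under a water-tolerant Lewis acid puts C1 on C8a; the configurations at C8a and C4a are erased later.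

Step 14
Reactants: 22 (1R,6R)-3-(hydroxymethyl)-1-methyl-2-oxo-4-[(3E)-pent-3-en-1-yn-1-yl]-6-(triethylsilyloxy)cyclohexyl ArCO2
Product: 23 (1R,6R)-1-methyl-4-[(3E)-pent-3-en-1-yn-1-yl]-2,6-bis(triethylsilyloxy)-3-[(triethylsilyloxy)methyl]cyclohex-2-en-1-yl ArCO2
Conditions: TESOTf (3 equiv), Et3N, CH2Cl2, 0 °C → rt
Reagents that add atoms: triethylsilyl trifluoromethanesulfonate, CC[Si](CC)(CC)OS(=O)(=O)C(F)(F)F
Why: Silylation of the primary alcohol and soft enolisation of the ketone, which again has a single enolisable position (C8a), give the tetrasubstituted silyl enol ether.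

Step 15
Reactants: 23 (1R,6R)-1-methyl-4-[(3E)-pent-3-en-1-yn-1-yl]-2,6-bis(triethylsilyloxy)-3-[(triethylsilyloxy)methyl]cyclohex-2-en-1-yl ArCO2
Product: 26 (1R,6R)-1-methyl-2-oxo-4-[(3E)-pent-3-en-1-yn-1-yl]-6-(triethylsilyloxy)-3-[(triethylsilyloxy)methyl]cyclohex-3-en-1-yl ArCO2, via alpha-phenylselanyl ketone 24 (not isolated), via selenoxide 25 (not isolated)
Conditions: PhSeCl (1.05 equiv), CH2Cl2, −78 °C; then 30 % H2O2, pyridine, 0 °C → rt
Reagents that add atoms: none
Why: Electrophilic selenenylation of the silyl enol ether at C8a anti to the pseudo-axial C4a alkynyl group, oxidation and selenoxide syn-elimination towards the cis C4a–H (elimination towards the oxygen-bearing C1 is disfavoured) should restore the C8a=C4a enone.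

Step 16
Reactants: 26 (1R,6R)-1-methyl-2-oxo-4-[(3E)-pent-3-en-1-yn-1-yl]-6-(triethylsilyloxy)-3-[(triethylsilyloxy)methyl]cyclohex-3-en-1-yl ArCO2
Product: 27 (1R,6R)-6-hydroxy-3-(hydroxymethyl)-1-methyl-2-oxo-4-[(3E)-pent-3-en-1-yn-1-yl]cyclohex-3-en-1-yl 4-hydroxy-2-methoxy-6-methylbenzoate
Conditions: TBAF, AcOH (1:1, 4 equiv), THF, 0 °C → rt
Reagents that add atoms: none
Why: Fluoride-mediated cleavage of the two alkyl triethylsilyl ethers and the aryl triisopropylsilyl ether, buffered with acetic acid so that the beta-hydroxy ketone and the hindered ester never meet free alkoxide; material that has already cyclised is carried into step 17.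

Step 17
Reactants: 27 (1R,6R)-6-hydroxy-3-(hydroxymethyl)-1-methyl-2-oxo-4-[(3E)-pent-3-en-1-yn-1-yl]cyclohex-3-en-1-yl 4-hydroxy-2-methoxy-6-methylbenzoate
Product: 28 (6R,7R)-6-hydroxy-7-methyl-8-oxo-3-[(1E)-prop-1-en-1-yl]-5,6,7,8-tetrahydro-1H-isochromen-7-yl 4-hydroxy-2-methoxy-6-methylbenzoate (target)
Conditions: (Ph3P)AuNTf2 (5 mol %), CH2Cl2, rt
Reagents that add atoms: none
Why: Gold-catalysed intramolecular hydroalkoxylation (cycloisomerisation) of the alkyne, in which conjugation with the enone makes C3 the electrophilic terminus, so the C1 hydroxyl should close 6-endo-dig to the 1H-isochromene without affecting C6 or C7.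

Compound list
1 | 2,4-dihydroxy-6-methylbenzaldehyde | O=Cc1c(C)cc(O)cc1O | starting material
2 | 2-hydroxy-6-methyl-4-(triisopropylsilyloxy)benzaldehyde | O=Cc1c(C)cc(O[Si](C(C)C)(C(C)C)C(C)C)cc1O | intermediate
3 | 2-methoxy-6-methyl-4-(triisopropylsilyloxy)benzaldehyde | O=Cc1c(C)cc(O[Si](C(C)C)(C(C)C)C(C)C)cc1OC | intermediate
4 | 2-methoxy-6-methyl-4-(triisopropylsilyloxy)benzoic acid | OC(=O)c1c(C)cc(O[Si](C(C)C)(C(C)C)C(C)C)cc1OC | intermediate
5 | 2-bromopropanoyl chloride (racemic) | CC(Br)C(Cl)=O | starting material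
6 | 2-bromo-N-methoxy-N-methylpropanamide (racemic) | CC(Br)C(=O)N(C)OC | intermediate
7 | 5-bromopent-1-ene | C=CCCCBr | starting material
8 | pent-4-enylmagnesium bromide | C=CCCC[Mg]Br | intermediate (not isolated)
9 | bromomagnesium 2-bromo-3-[methoxy(methyl)amino]oct-7-en-3-olate (tetrahedral chelate) | CC(Br)C(O[Mg]Br)(CCCC=C)N(C)OC | intermediate (not isolated)
10 | 2-bromooct-7-en-3-one (racemic) | CC(Br)C(=O)CCCC=C | intermediate
11 | 3-oxooct-7-en-2-yl 2-methoxy-6-methyl-4-(triisopropylsilyloxy)benzoate (racemic) | CC(OC(=O)c1c(C)cc(O[Si](C(C)C)(C(C)C)C(C)C)cc1OC)C(=O)CCCC=C | intermediate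
12 | 3-oxo-6-(1,2,4-trioxolan-3-yl)hexan-2-yl 2-methoxy-6-methyl-4-(triisopropylsilyloxy)benzoate (secondary ozonide) | CC(OC(=O)c1c(C)cc(O[Si](C(C)C)(C(C)C)C(C)C)cc1OC)C(=O)CCCC2OCOO2 | intermediate (not isolated)
13 | 3,7-dioxoheptan-2-yl 2-methoxy-6-methyl-4-(triisopropylsilyloxy)benzoate (racemic 6-aroyloxy-5-oxoheptanal) | CC(OC(=O)c1c(C)cc(O[Si](C(C)C)(C(C)C)C(C)C)cc1OC)C(=O)CCCC=O | intermediate
14 | (1R,2R)-2-hydroxy-1-methyl-6-oxocyclohexyl 2-methoxy-6-methyl-4-(triisopropylsilyloxy)benzoate | C1CC(=O)[C@](C)(OC(=O)c2c(C)cc(O[Si](C(C)C)(C(C)C)C(C)C)cc2OC)[C@H](O)C1 | intermediate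
15 | (1R,6R)-1-methyl-2,6-bis(triethylsilyloxy)cyclohex-2-en-1-yl 2-methoxy-6-methyl-4-(triisopropylsilyloxy)benzoate | C1C=C(O[Si](CC)(CC)CC)[C@](C)(OC(=O)c2c(C)cc(O[Si](C(C)C)(C(C)C)C(C)C)cc2OC)[C@H](O[Si](CC)(CC)CC)C1 | intermediate
16 | (1R,6R)-1-methyl-2-oxo-6-(triethylsilyloxy)cyclohex-3-en-1-yl 2-methoxy-6-methyl-4-(triisopropylsilyloxy)benzoate | C1=CC(=O)[C@](C)(OC(=O)c2c(C)cc(O[Si](C(C)C)(C(C)C)C(C)C)cc2OC)[C@H](O[Si](CC)(CC)CC)C1 | intermediate
17 | (E)-but-2-enal | C/C=C/C=O | starting material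
18 | (3E)-1,1-dibromopenta-1,3-diene | C/C=C/C=C(Br)Br | intermediate
19 | lithium (3E)-pent-3-en-1-yn-1-ide | C/C=C/C#C[Li] | intermediate (not isolated)
20 | bromo[(3E)-pent-3-en-1-yn-1-yl]zinc | C/C=C/C#C[Zn]Br | intermediate (not isolated)
21 | (1R,6R)-2-(tert-butyldimethylsilyloxy)-1-methyl-4-[(3E)-pent-3-en-1-yn-1-yl]-6-(triethylsilyloxy)cyclohex-2-en-1-yl 2-methoxy-6-methyl-4-(triisopropylsilyloxy)benzoate (C4 epimers) | C/C=C/C#CC1C=C(O[Si](C)(C)C(C)(C)C)[C@](C)(OC(=O)c2c(C)cc(O[Si](C(C)C)(C(C)C)C(C)C)cc2OC)[C@H](O[Si](CC)(CC)CC)C1 | intermediate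
22 | (1R,6R)-3-(hydroxymethyl)-1-methyl-2-oxo-4-[(3E)-pent-3-en-1-yn-1-yl]-6-(triethylsilyloxy)cyclohexyl 2-methoxy-6-methyl-4-(triisopropylsilyloxy)benzoate (C3, C4 not defined) | C/C=C/C#CC1C(CO)C(=O)[C@](C)(OC(=O)c2c(C)cc(O[Si](C(C)C)(C(C)C)C(C)C)cc2OC)[C@H](O[Si](CC)(CC)CC)C1 | intermediate
23 | (1R,6R)-1-methyl-4-[(3E)-pent-3-en-1-yn-1-yl]-2,6-bis(triethylsilyloxy)-3-[(triethylsilyloxy)methyl]cyclohex-2-en-1-yl 2-methoxy-6-methyl-4-(triisopropylsilyloxy)benzoate | C/C=C/C#CC1C(CO[Si](CC)(CC)CC)=C(O[Si](CC)(CC)CC)[C@](C)(OC(=O)c2c(C)cc(O[Si](C(C)C)(C(C)C)C(C)C)cc2OC)[C@H](O[Si](CC)(CC)CC)C1 | intermediate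
24 | (1R,6R)-1-methyl-2-oxo-4-[(3E)-pent-3-en-1-yn-1-yl]-3-(phenylselanyl)-6-(triethylsilyloxy)-3-[(triethylsilyloxy)methyl]cyclohexyl 2-methoxy-6-methyl-4-(triisopropylsilyloxy)benzoate (C3, C4 not defined) | C/C=C/C#CC1C(CO[Si](CC)(CC)CC)([Se]c2ccccc2)C(=O)[C@](C)(OC(=O)c3c(C)cc(O[Si](C(C)C)(C(C)C)C(C)C)cc3OC)[C@H](O[Si](CC)(CC)CC)C1 | intermediate (not isolated)
25 | selenoxide of 24 (3-benzeneseleninyl compound) | C/C=C/C#CC1C(CO[Si](CC)(CC)CC)([Se](=O)c2ccccc2)C(=O)[C@](C)(OC(=O)c3c(C)cc(O[Si](C(C)C)(C(C)C)C(C)C)cc3OC)[C@H](O[Si](CC)(CC)CC)C1 | intermediate (not isolated)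
26 | (1R,6R)-1-methyl-2-oxo-4-[(3E)-pent-3-en-1-yn-1-yl]-6-(triethylsilyloxy)-3-[(triethylsilyloxy)methyl]cyclohex-3-en-1-yl 2-methoxy-6-methyl-4-(triisopropylsilyloxy)benzoate | C/C=C/C#CC1=C(CO[Si](CC)(CC)CC)C(=O)[C@](C)(OC(=O)c2c(C)cc(O[Si](C(C)C)(C(C)C)C(C)C)cc2OC)[C@H](O[Si](CC)(CC)CC)C1 | intermediate
27 | (1R,6R)-6-hydroxy-3-(hydroxymethyl)-1-methyl-2-oxo-4-[(3E)-pent-3-en-1-yn-1-yl]cyclohex-3-en-1-yl 4-hydroxy-2-methoxy-6-methylbenzoate | C/C=C/C#CC1=C(CO)C(=O)[C@](C)(OC(=O)c2c(C)cc(O)cc2OC)[C@H](O)C1 | intermediate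
28 | (6R,7R)-6-hydroxy-7-methyl-8-oxo-3-[(1E)-prop-1-en-1-yl]-5,6,7,8-tetrahydro-1H-isochromen-7-yl 4-hydroxy-2-methoxy-6-methylbenzoate | C/C=C/C1=CC2=C(CO1)C(=O)[C@](C)(OC(=O)c1c(C)cc(O)cc1OC)[C@H](O)C2 | target

Total steps: 17
Longest linear sequence: 14 steps (1, 2, 3, 6, 7, 8, 9, 10, 12, 13, 14, 15, 16, 17)

Steps most likely to fail

Step 8. Enolisation of the acyloxy ketone by the chiral base may be too slow, or the faces of enolate and aldehyde may be poorly differentiated, so that cyclisation is sluggish or poorly stereoselective and aldehyde self-condensation competes. Fallback (known chemistry): setting out from 13, the cyclisation is run with an achiral amidine (DBU, THF, 0 °C), an ordinary base-mediated aldol addition of a 1,5-keto aldehyde, to give the racemic cis aldol rac-(1R*,2R*)-2-hydroxy-1-methyl-6-oxocyclohexyl ArCO2 F1. Any trans isomer is removed on silica and the enantiomers are separated by preparative chromatography on a chiral stationary phase (amylose tris(3,5-dimethylphenylcarbamate), CO2/MeOH). The (1R,2R) enantiomer is 14, where the route is rejoined.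

Step 13. Protodesilylation of the tert-butyldimethylsilyl enol ether may outpace C–C bond formation, or the Lewis acid may loosen the C6 silyl ether. Fallback: the order of the two C–C bond formations is reversed. Setting out from enone 16, a Morita–Baylis–Hillman reaction (37 % aq HCHO, DMAP, THF/H2O, rt) puts the hydroxymethyl group on C8a and gives (1R,6R)-3-(hydroxymethyl)-1-methyl-2-oxo-6-(triethylsilyloxy)cyclohex-3-en-1-yl ArCO2 F2. Silylation (TESCl, imidazole, CH2Cl2) gives (1R,6R)-1-methyl-2-oxo-6-(triethylsilyloxy)-3-[(triethylsilyloxy)methyl]cyclohex-3-en-1-yl ArCO2 F3. Conjugate addition of 20 promoted by TESOTf (Et2O, −40 °C) then delivers the tetrasubstituted triethylsilyl enol ether 23 directly, where the route is rejoined.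

Step 15. Selenenylation on the face syn to the alkynyl group would leave no syn hydrogen at C4a, so that the selenoxide eliminates towards C1 or not at all; electrophilic selenium may also attack the enyne. Fallback: the oxidation state is relayed through C1. Setting out from 22, Dess–Martin oxidation (CH2Cl2, NaHCO3, rt) gives the beta-keto aldehyde, written as its enol (1R,6R)-3-(hydroxymethylidene)-1-methyl-2-oxo-4-[(3E)-pent-3-en-1-yn-1-yl]-6-(triethylsilyloxy)cyclohexyl ArCO2 F4. DDQ (1,4-dioxane, rt), the classical dehydrogenation of 2-hydroxymethylene ketones with no syn requirement, gives (1R,6R)-3-formyl-1-methyl-2-oxo-4-[(3E)-pent-3-en-1-yn-1-yl]-6-(triethylsilyloxy)cyclohex-3-en-1-yl ArCO2 F5. Luche reduction of the aldehyde (NaBH4, CeCl3·7H2O, MeOH, −78 °C) gives (1R,6R)-3-(hydroxymethyl)-1-methyl-2-oxo-4-[(3E)-pent-3-en-1-yn-1-yl]-6-(triethylsilyloxy)cyclohex-3-en-1-yl ArCO2 F6. Desilylation as in step 16 (TBAF, AcOH, THF) leads to 27, where the route is rejoined.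

Further compounds
F1 | step 8 | rac-(1R*,2R*)-2-hydroxy-1-methyl-6-oxocyclohexyl 2-methoxy-6-methyl-4-(triisopropylsilyloxy)benzoate (racemate of 14) | C1CC(=O)[C@](C)(OC(=O)c2c(C)cc(O[Si](C(C)C)(C(C)C)C(C)C)cc2OC)[C@H](O)C1.C1CC(=O)[C@@](C)(OC(=O)c2c(C)cc(O[Si](C(C)C)(C(C)C)C(C)C)cc2OC)[C@@H](O)C1
F2 | step 13 | (1R,6R)-3-(hydroxymethyl)-1-methyl-2-oxo-6-(triethylsilyloxy)cyclohex-3-en-1-yl 2-methoxy-6-methyl-4-(triisopropylsilyloxy)benzoate | C1=C(CO)C(=O)[C@](C)(OC(=O)c2c(C)cc(O[Si](C(C)C)(C(C)C)C(C)C)cc2OC)[C@H](O[Si](CC)(CC)CC)C1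
F3 | step 13 | (1R,6R)-1-methyl-2-oxo-6-(triethylsilyloxy)-3-[(triethylsilyloxy)methyl]cyclohex-3-en-1-yl 2-methoxy-6-methyl-4-(triisopropylsilyloxy)benzoate | C1=C(CO[Si](CC)(CC)CC)C(=O)[C@](C)(OC(=O)c2c(C)cc(O[Si](C(C)C)(C(C)C)C(C)C)cc2OC)[C@H](O[Si](CC)(CC)CC)C1
F4 | step 15 | (1R,6R)-3-(hydroxymethylidene)-1-methyl-2-oxo-4-[(3E)-pent-3-en-1-yn-1-yl]-6-(triethylsilyloxy)cyclohexyl 2-methoxy-6-methyl-4-(triisopropylsilyloxy)benzoate (enol of the beta-keto aldehyde) | C/C=C/C#CC1C(=CO)C(=O)[C@](C)(OC(=O)c2c(C)cc(O[Si](C(C)C)(C(C)C)C(C)C)cc2OC)[C@H](O[Si](CC)(CC)CC)C1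
F5 | step 15 | (1R,6R)-3-formyl-1-methyl-2-oxo-4-[(3E)-pent-3-en-1-yn-1-yl]-6-(triethylsilyloxy)cyclohex-3-en-1-yl 2-methoxy-6-methyl-4-(triisopropylsilyloxy)benzoate | C/C=C/C#CC1=C(C=O)C(=O)[C@](C)(OC(=O)c2c(C)cc(O[Si](C(C)C)(C(C)C)C(C)C)cc2OC)[C@H](O[Si](CC)(CC)CC)C1
F6 | step 15 | (1R,6R)-3-(hydroxymethyl)-1-methyl-2-oxo-4-[(3E)-pent-3-en-1-yn-1-yl]-6-(triethylsilyloxy)cyclohex-3-en-1-yl 2-methoxy-6-methyl-4-(triisopropylsilyloxy)benzoate | C/C=C/C#CC1=C(CO)C(=O)[C@](C)(OC(=O)c2c(C)cc(O[Si](C(C)C)(C(C)C)C(C)C)cc2OC)[C@H](O[Si](CC)(CC)CC)C1
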